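**Retrosynthetic overview**
1. Endgame: the C-3 ketone comes from a silyl-protected carbinol, the 1,2-epoxide from C-10-hydroxyl-directed epoxidation of a Z C-1=C-2 alkene, and the 8-angelate is installed after C-8 is inverted by oxidation and 1,3-anti reduction.
2. Key disconnection: the γ-lactone ring (O–C-6 and C-11–C-7 bonds) is removed as 2-bromoacrylic acid. The enabling feature is that the lactone is cis-fused at C-6/C-7 and C-6 is allylic to the Z C-4=C-5 bond, so it is the syn carbo-oxygenation product of a ring Z,Z-1,3-diene C-4=C-5–C-6=C-7.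
3. Ten-membered ring: closed as a cyclodeca-1,6-diyne by acetylide addition of C-2 to a C-3 aldehyde; the Z alkenes come from a Z vinyl iodide (C-4=C-5) and syn semi-hydrogenation (C-1=C-2, C-6=C-7).
4. Fragments: a diyne diol (C-6 to C-2, stereocentres C-8 and C-10) from an asymmetric ynone/ynal aldol and chelation-controlled MeMgBr addition; C-3 to C-5 from propargyl alcohol; union by Sonogashira coupling.
5. Ring order: 1,3-dioxane (temporary acetonide), ten-membered carbocycle, γ-lactone (key step), oxirane.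

Key step: step 13

Remark: locants C-1 to C-15 are those of the target (ring C-1 to C-10, lactone C-11/C-12, exocyclic methylene C-13, methyls C-14 on C-10 and C-15 on C-4) and are used for the macrocyclic intermediates.
Remark: the ProPhenol enantiomer in step 1 is the one that gives the 5S aldol 3; C-3 is carried as a mixture of epimers from step 9 to step 18 because it ends as the ketone.

**Route**

Step 1
Reactants: 1 3-(trimethylsilyl)prop-2-ynal; 2 4-(triisopropylsilyl)but-3-yn-2-one
Product: 3 (5S)-5-hydroxy-1-(triisopropylsilyl)-7-(trimethylsilyl)hepta-1,6-diyn-3-one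
Conditions: ProPhenol (10 mol %, enantiomer giving (5S)-3), Et2Zn (20 mol %), 4 Å MS, THF, 0 °C
Reagents that add atoms: none
Why: Dinuclear zinc–ProPhenol direct aldol addition of a methyl ynone to a non-enolisable ynal; the chiral zinc pocket selects the aldehyde face and should set the carbinol (later C-8) as S.

Step 2
Reactants: 3 (5S)-5-hydroxy-1-(triisopropylsilyl)-7-(trimethylsilyl)hepta-1,6-diyn-3-one
Product: 4 (3R,5S)-3-methyl-1-(triisopropylsilyl)-7-(trimethylsilyl)hepta-1,6-diyne-3,5-diol
Conditions: MeMgBr (3 equiv), CH2Cl2/Et2O, −78 °C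
Reagents that add atoms: methylmagnesium bromide, C[Mg]Br
Why: Chelation-controlled Grignard addition: the magnesium alkoxide and the ketone form a six-membered chelate and methyl attacks axially, trans to the alkynyl group on the carbinol carbon, which should give the tertiary alcohol (later C-10) syn to the secondary one along the diyne chain.

Step 3
Reactants: 4 (3R,5S)-3-methyl-1-(triisopropylsilyl)-7-(trimethylsilyl)hepta-1,6-diyne-3,5-diol
Product: 5 (4R,6S)-2,2,4-trimethyl-4-[(triisopropylsilyl)ethynyl]-6-[(trimethylsilyl)ethynyl]-1,3-dioxane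
Conditions: 2,2-dimethoxypropane, PPTS (cat.), CH2Cl2, rt
Reagents that add atoms: 2,2-dimethoxypropane, COC(C)(C)OC
Why: Acid-catalysed transketalisation gives the acetonide of the syn-1,3-diol, which masks both hydroxyls and, with both alkynyl groups axial, holds the two alkyne arms parallel for the later ring closure.

Step 4
Reactants: 5 (4R,6S)-2,2,4-trimethyl-4-[(triisopropylsilyl)ethynyl]-6-[(trimethylsilyl)ethynyl]-1,3-dioxane
Product: 6 (4R,6S)-6-ethynyl-2,2,4-trimethyl-4-[(triisopropylsilyl)ethynyl]-1,3-dioxane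
Conditions: K2CO3 (cat.), MeOH, rt
Reagents that add atoms: none
Why: Base-mediated protodesilylation cleaves the alkynyl–SiMe3 bond while the bulkier alkynyl–Si(iPr)3 bond should stay.

Step 5
Reactants: 7 prop-2-yn-1-ol
Product: 9 (Z)-3-iodo-2-methylprop-2-en-1-ol, via alkenylmagnesium alkoxide 8 (not isolated)
Conditions: MeMgBr (2.5 equiv), CuI (10 mol %), Et2O, 0 °C to rt; then I2, −20 °C
Reagents that add atoms: methylmagnesium bromide, C[Mg]Br; iodine, II
Why: Copper-catalysed anti-carbomagnesiation of the propargylic magnesium alkoxide puts methyl on the internal carbon and magnesium cis to the CH2O group in a five-membered chelate, and iodinolysis with retention should fix the Z vinyl iodide.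

Step 6
Reactants: 6 (4R,6S)-6-ethynyl-2,2,4-trimethyl-4-[(triisopropylsilyl)ethynyl]-1,3-dioxane; 9 (Z)-3-iodo-2-methylprop-2-en-1-ol
Product: 10 (Z)-2-methyl-5-{(4S,6R)-2,2,6-trimethyl-6-[(triisopropylsilyl)ethynyl]-1,3-dioxan-4-yl}pent-2-en-4-yn-1-ol
Conditions: Pd(PPh3)2Cl2 (3 mol %), CuI (6 mol %), Et3N, THF, rt
Reagents that add atoms: none
Why: Sonogashira coupling proceeds with retention of the Z vinyl iodide geometry and tolerates the free allylic alcohol.

Step 7
Reactants: 10 (Z)-2-methyl-5-{(4S,6R)-2,2,6-trimethyl-6-[(triisopropylsilyl)ethynyl]-1,3-dioxan-4-yl}pent-2-en-4-yn-1-ol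
Product: 11 (Z)-5-[(4S,6R)-6-ethynyl-2,2,6-trimethyl-1,3-dioxan-4-yl]-2-methylpent-2-en-4-yn-1-ol
Conditions: Bu4NF (1.1 equiv), THF, 0 °C
Reagents that add atoms: none
Why: Fluoride-induced protodesilylation of the alkynylsilane; the acetonide and the allylic alcohol should be inert.

Step 8
Reactants: 11 (Z)-5-[(4S,6R)-6-ethynyl-2,2,6-trimethyl-1,3-dioxan-4-yl]-2-methylpent-2-en-4-yn-1-ol
Product: 12 (Z)-5-[(4S,6R)-6-ethynyl-2,2,6-trimethyl-1,3-dioxan-4-yl]-2-methylpent-2-en-4-ynal
Conditions: MnO2 (activated, excess), CH2Cl2, rt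
Reagents that add atoms: none
Why: Chemoselective MnO2 oxidation of the primary allylic alcohol should give the Z enynal without touching the alkynes or the acetonide.

Step 9
Reactants: 12 (Z)-5-[(4S,6R)-6-ethynyl-2,2,6-trimethyl-1,3-dioxan-4-yl]-2-methylpent-2-en-4-ynal
Product: 14 (4Z,8S,10R)-8,10-O-isopropylidene-4,10-dimethylcyclodec-4-ene-1,6-diyne-3,8,10-triol (both C-3 epimers), via lithium acetylide 13 (not isolated)
Conditions: LiN(SiMe3)2 (1.3 equiv), CeCl3 (3 equiv), THF (0.002 M), −78 to −20 °C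
Reagents that add atoms: none
Why: Intramolecular acetylide addition to the aldehyde at high dilution should close the ten-membered ring as a cyclodeca-1,6-diyne, a ring type in which two alkynes sit parallel across the ring; the new C-3 carbinol forms without control, which does not matter because C-3 ends as the ketone.

Step 10
Reactants: 14 (4Z,8S,10R)-8,10-O-isopropylidene-4,10-dimethylcyclodec-4-ene-1,6-diyne-3,8,10-triol
Product: 15 3-O-(tert-butyldimethylsilyl) ether of 14
Conditions: TBSOTf, 2,6-lutidine, CH2Cl2, −78 °C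
Reagents that add atoms: tert-butyldimethylsilyl triflate, CC(C)(C)[Si](C)(C)OS(=O)(=O)C(F)(F)F
Why: Silylation of the only free hydroxyl protects C-3 at the alcohol level, so that no dienone is present during the steps that follow.

Step 11
Reactants: 15 3-O-(tert-butyldimethylsilyl) ether of 14
Product: 16 (1Z,4Z,6Z,8S,10R)-3-(tert-butyldimethylsilyloxy)-8,10-O-isopropylidene-4,10-dimethylcyclodeca-1,4,6-triene-8,10-diol
Conditions: H2 (1 atm), Pd/CaCO3 poisoned with Pb(OAc)2 (Lindlar catalyst), quinoline, EtOAc, rt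
Reagents that add atoms: none
Why: Lindlar semi-hydrogenation adds hydrogen syn to both ring alkynes, so the C-1=C-2 and C-6=C-7 double bonds can only be Z.

Step 12
Reactants: 16 (1Z,4Z,6Z,8S,10R)-3-(tert-butyldimethylsilyloxy)-8,10-O-isopropylidene-4,10-dimethylcyclodeca-1,4,6-triene-8,10-diol
Product: 17 (1Z,4Z,6Z,8S,10R)-3-(tert-butyldimethylsilyloxy)-4,10-dimethylcyclodeca-1,4,6-triene-8,10-diol
Conditions: PPTS (cat.), MeOH, rt
Reagents that add atoms: none
Why: Mild acid-catalysed methanolysis of the acetonide should free the C-8 and C-10 hydroxyls while the secondary silyl ether survives.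

Step 13
Reactants: 17 (1Z,4Z,6Z,8S,10R)-3-(tert-butyldimethylsilyloxy)-4,10-dimethylcyclodeca-1,4,6-triene-8,10-diol; 18 2-bromoprop-2-enoic acid
Product: 19 (1Z,4Z,6S,7R,8S,10R)-3-(tert-butyldimethylsilyloxy)-8,10-dihydroxygermacra-1,4,11(13)-trien-12,6-olide
Conditions: Pd(OAc)2 (10 mol %), P(2-furyl)3 (20 mol %), NaHCO3 (3 equiv), n-Bu4NCl (1 equiv), BHT (cat.), DMF, 60 °C
Reagents that add atoms: none
Why: Proposed new method: zerovalent palladium inserts into the C–Br bond of 2-bromoacrylate, the α-carboxyvinyl palladium species adds across the C-6=C-7 bond with the vinyl carbon going to the unsubstituted diene terminus C-7, and the resulting π-allyl palladium (C-6/C-5/C-4) is closed at C-6 by the carboxylate held on the same face. The closest known reaction type is the Larock heteroannulation of 1,3-dienes, including cyclic ones, by aryl and vinylic halides that carry a carboxylic acid or hydroxyl group, which is not assumed to have been shown for 2-bromoacrylic acid on a macrocyclic diene. The lactone ring closes by inner-sphere C–O bond formation from a six-membered oxapalladacycle, formally a 5-exo attack of the carboxylate on the allyl terminus, and because both new bonds reach one face of a Z alkene the ring fusion at C-6/C-7 can only be cis. The face is set by the C-8 stereocentre: allylic 1,3-strain with C-5 keeps H-8 in the plane of the C-6=C-7 bond, C-9 and the twisted C-4=C-5 bond cover the inner face, and the free C-8 hydroxyl on the outer face can guide palladium, so C-11 should enter on the face that carries O-8 in this conformer, which places O-8 and C-11 trans across the ring as in 19. The step needs regioselectivity between the diene termini and between the allyl ends, and chemoselectivity against the isolated C-1=C-2 alkene; the CH terminus C-7 versus the fully substituted C-4, the five-membered ring size and the hindered position of C-1=C-2 between two substituted carbons should secure these. The C-4=C-5 bond is released Z because the allyl unit stays locked in the ten-membered ring.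

Step 14
Reactants: 19 (1Z,4Z,6S,7R,8S,10R)-3-(tert-butyldimethylsilyloxy)-8,10-dihydroxygermacra-1,4,11(13)-trien-12,6-olide
Product: 20 (1Z,4Z,6S,7S,10R)-3-(tert-butyldimethylsilyloxy)-10-hydroxy-8-oxogermacra-1,4,11(13)-trien-12,6-olide
Conditions: Dess–Martin periodinane (1.2 equiv), CH2Cl2, 0 °C
Reagents that add atoms: none
Why: Dess–Martin oxidation of the only secondary alcohol removes the C-8 stereocentre that steered step 13; the tertiary C-10 alcohol cannot be oxidised.

Step 15
Reactants: 20 (1Z,4Z,6S,7S,10R)-3-(tert-butyldimethylsilyloxy)-10-hydroxy-8-oxogermacra-1,4,11(13)-trien-12,6-olide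
Product: 21 (1Z,4Z,6S,7R,8R,10R)-3-(tert-butyldimethylsilyloxy)-8,10-dihydroxygermacra-1,4,11(13)-trien-12,6-olide
Conditions: Me4NBH(OAc)3 (5 equiv), MeCN/AcOH (1:1), −30 °C
Reagents that add atoms: none
Why: Evans–Saksena reduction: the C-10 alkoxyborohydride delivers hydride intramolecularly through a chair six-membered transition state, which should give the 1,3-anti diol and thus the 8R carbinol of the target.

Step 16
Reactants: 21 (1Z,4Z,6S,7R,8R,10R)-3-(tert-butyldimethylsilyloxy)-8,10-dihydroxygermacra-1,4,11(13)-trien-12,6-olide; 22 (Z)-2-methylbut-2-enoic acid (angelic acid)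
Product: 24 (1Z,4Z,6S,7R,8R,10R)-8-angeloyloxy-3-(tert-butyldimethylsilyloxy)-10-hydroxygermacra-1,4,11(13)-trien-12,6-olide, via mixed anhydride 23 (not isolated)
Conditions: 22, 2,4,6-trichlorobenzoyl chloride, Et3N, toluene, rt; then 21, toluene, 80 °C
Reagents that add atoms: none
Why: Yamaguchi esterification through the mixed anhydride should acylate the secondary C-8 alcohol in preference to the tertiary one and, run without DMAP, is expected to keep the Z geometry of the angelate.

Step 17
Reactants: 24 (1Z,4Z,6S,7R,8R,10R)-8-angeloyloxy-3-(tert-butyldimethylsilyloxy)-10-hydroxygermacra-1,4,11(13)-trien-12,6-olide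
Product: 25 (1S,2R,4Z,6S,7R,8R,10R)-8-angeloyloxy-3-(tert-butyldimethylsilyloxy)-1,2-epoxy-10-hydroxygermacra-4,11(13)-dien-12,6-olide
Conditions: VO(acac)2 (10 mol %), t-BuOOH (1.5 equiv, decane), CH2Cl2, 0 °C
Reagents that add atoms: tert-butyl hydroperoxide, CC(C)(C)OO
Why: Hydroxyl-directed epoxidation: the vanadium alkylperoxide bound to the C-10 alkoxide delivers oxygen to the adjacent Z alkene on the hydroxyl face (cis epoxy alcohol, cis epoxide from the Z alkene), while the other alkenes lack a free allylic hydroxyl or are electron-poor.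

Step 18
Reactants: 25 (1S,2R,4Z,6S,7R,8R,10R)-8-angeloyloxy-3-(tert-butyldimethylsilyloxy)-1,2-epoxy-10-hydroxygermacra-4,11(13)-dien-12,6-olide
Product: 26 (1S,2S,4Z,6S,7R,8R,10R)-8-angeloyloxy-1,2-epoxy-3,10-dihydroxygermacra-4,11(13)-dien-12,6-olide
Conditions: HF·pyridine, pyridine, THF, 0 °C to rt
Reagents that add atoms: none
Why: Buffered fluoride cleavage of the silyl ether should spare the epoxide, the angelate and the α-methylene lactone.

Step 19
Reactants: 26 (1S,2S,4Z,6S,7R,8R,10R)-8-angeloyloxy-1,2-epoxy-3,10-dihydroxygermacra-4,11(13)-dien-12,6-olide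
Product: 27 (1S,2R,4Z,6S,7R,8R,10R)-8-angeloyloxy-1,2-epoxy-10-hydroxy-3-oxogermacra-4,11(13)-dien-12,6-olide (target)
Conditions: Dess–Martin periodinane, NaHCO3, CH2Cl2, 0 °C to rt
Reagents that add atoms: none
Why: Dess–Martin oxidation of the secondary allylic epoxy alcohol should give the C-3 ketone and removes the stereocentre carried as a mixture.

**Compound list**

1 | 3-(trimethylsilyl)prop-2-ynal | O=CC#C[Si](C)(C)C | starting material
2 | 4-(triisopropylsilyl)but-3-yn-2-one | CC(=O)C#C[Si](C(C)C)(C(C)C)C(C)C | starting material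
3 | (5S)-5-hydroxy-1-(triisopropylsilyl)-7-(trimethylsilyl)hepta-1,6-diyn-3-one | C[Si](C)(C)C#C[C@@H](O)CC(=O)C#C[Si](C(C)C)(C(C)C)C(C)C | intermediate
4 | (3R,5S)-3-methyl-1-(triisopropylsilyl)-7-(trimethylsilyl)hepta-1,6-diyne-3,5-diol | C[Si](C)(C)C#C[C@@H](O)C[C@@](C)(O)C#C[Si](C(C)C)(C(C)C)C(C)C | intermediate
5 | (4R,6S)-2,2,4-trimethyl-4-[(triisopropylsilyl)ethynyl]-6-[(trimethylsilyl)ethynyl]-1,3-dioxane | C[Si](C)(C)C#C[C@@H]1C[C@@](C)(OC(C)(C)O1)C#C[Si](C(C)C)(C(C)C)C(C)C | intermediate
6 | (4R,6S)-6-ethynyl-2,2,4-trimethyl-4-[(triisopropylsilyl)ethynyl]-1,3-dioxane | C#C[C@@H]1C[C@@](C)(OC(C)(C)O1)C#C[Si](C(C)C)(C(C)C)C(C)C | intermediate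
7 | prop-2-yn-1-ol | C#CCO | starting material
8 | bromomagnesium (Z)-3-(bromomagnesio)-2-methylprop-2-en-1-olate | Br[Mg]OC/C(C)=C\[Mg]Br | intermediate (not isolated)
9 | (Z)-3-iodo-2-methylprop-2-en-1-ol | OC/C(C)=C\I | intermediate
10 | (Z)-2-methyl-5-{(4S,6R)-2,2,6-trimethyl-6-[(triisopropylsilyl)ethynyl]-1,3-dioxan-4-yl}pent-2-en-4-yn-1-ol | OC/C(C)=C\C#C[C@@H]1C[C@@](C)(OC(C)(C)O1)C#C[Si](C(C)C)(C(C)C)C(C)C | intermediate
11 | (Z)-5-[(4S,6R)-6-ethynyl-2,2,6-trimethyl-1,3-dioxan-4-yl]-2-methylpent-2-en-4-yn-1-ol | OC/C(C)=C\C#C[C@@H]1C[C@@](C)(OC(C)(C)O1)C#C | intermediate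
12 | (Z)-5-[(4S,6R)-6-ethynyl-2,2,6-trimethyl-1,3-dioxan-4-yl]-2-methylpent-2-en-4-ynal | O=C/C(C)=C\C#C[C@@H]1C[C@@](C)(OC(C)(C)O1)C#C | intermediate
13 | lithium acetylide of 12 | O=C/C(C)=C\C#C[C@@H]1C[C@@](C)(OC(C)(C)O1)C#C[Li] | intermediate (not isolated)
14 | (4Z,8S,10R)-8,10-O-isopropylidene-4,10-dimethylcyclodec-4-ene-1,6-diyne-3,8,10-triol, both C-3 epimers | OC1C#C[C@@]2(C)C[C@@H](C#C/C=C1/C)OC(C)(C)O2 | intermediate
15 | 3-O-(tert-butyldimethylsilyl) ether of 14 | CC(C)(C)[Si](C)(C)OC1C#C[C@@]2(C)C[C@@H](C#C/C=C1/C)OC(C)(C)O2 | intermediate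
16 | (1Z,4Z,6Z,8S,10R)-3-(tert-butyldimethylsilyloxy)-8,10-O-isopropylidene-4,10-dimethylcyclodeca-1,4,6-triene-8,10-diol | CC(C)(C)[Si](C)(C)OC1/C=C\[C@@]2(C)C[C@@H](/C=C\C=C1\C)OC(C)(C)O2 | intermediate
17 | (1Z,4Z,6Z,8S,10R)-3-(tert-butyldimethylsilyloxy)-4,10-dimethylcyclodeca-1,4,6-triene-8,10-diol | CC(C)(C)[Si](C)(C)OC1/C=C\[C@](C)(O)C[C@H](O)/C=C\C=C1\C | intermediate
18 | 2-bromoprop-2-enoic acid | C=C(Br)C(=O)O | starting material
19 | (1Z,4Z,6S,7R,8S,10R)-3-(tert-butyldimethylsilyloxy)-8,10-dihydroxygermacra-1,4,11(13)-trien-12,6-olide | C=C1C(=O)O[C@H]2/C=C(/C)C(O[Si](C)(C)C(C)(C)C)/C=C\[C@](C)(O)C[C@H](O)[C@@H]12 | intermediate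
20 | (1Z,4Z,6S,7S,10R)-3-(tert-butyldimethylsilyloxy)-10-hydroxy-8-oxogermacra-1,4,11(13)-trien-12,6-olide | C=C1C(=O)O[C@H]2/C=C(/C)C(O[Si](C)(C)C(C)(C)C)/C=C\[C@](C)(O)CC(=O)[C@@H]12 | intermediate
21 | (1Z,4Z,6S,7R,8R,10R)-3-(tert-butyldimethylsilyloxy)-8,10-dihydroxygermacra-1,4,11(13)-trien-12,6-olide | C=C1C(=O)O[C@H]2/C=C(/C)C(O[Si](C)(C)C(C)(C)C)/C=C\[C@](C)(O)C[C@@H](O)[C@@H]12 | intermediate
22 | (Z)-2-methylbut-2-enoic acid (angelic acid) | C/C=C(/C)C(=O)O | starting material
23 | (Z)-2-methylbut-2-enoic 2,4,6-trichlorobenzoic anhydride | C/C=C(/C)C(=O)OC(=O)c1c(Cl)cc(Cl)cc1Cl | intermediate (not isolated)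
24 | (1Z,4Z,6S,7R,8R,10R)-8-angeloyloxy-3-(tert-butyldimethylsilyloxy)-10-hydroxygermacra-1,4,11(13)-trien-12,6-olide | C=C1C(=O)O[C@H]2/C=C(/C)C(O[Si](C)(C)C(C)(C)C)/C=C\[C@](C)(O)C[C@@H](OC(=O)/C(C)=C\C)[C@@H]12 | intermediate
25 | (1S,2R,4Z,6S,7R,8R,10R)-8-angeloyloxy-3-(tert-butyldimethylsilyloxy)-1,2-epoxy-10-hydroxygermacra-4,11(13)-dien-12,6-olide | C=C1C(=O)O[C@H]2/C=C(/C)C(O[Si](C)(C)C(C)(C)C)[C@@H]3O[C@@H]3[C@](C)(O)C[C@@H](OC(=O)/C(C)=C\C)[C@@H]12 | intermediate
26 | (1S,2S,4Z,6S,7R,8R,10R)-8-angeloyloxy-1,2-epoxy-3,10-dihydroxygermacra-4,11(13)-dien-12,6-olide | C=C1C(=O)O[C@H]2/C=C(/C)C(O)[C@@H]3O[C@@H]3[C@](C)(O)C[C@@H](OC(=O)/C(C)=C\C)[C@@H]12 | intermediate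
27 | (1S,2R,4Z,6S,7R,8R,10R)-8-angeloyloxy-1,2-epoxy-10-hydroxy-3-oxogermacra-4,11(13)-dien-12,6-olide | C=C1C(=O)O[C@H]2/C=C(/C)C(=O)[C@@H]3O[C@@H]3[C@](C)(O)C[C@@H](OC(=O)/C(C)=C\C)[C@@H]12 | target

**Step count**

Total steps: 19. Longest linear sequence: 18 (steps 1–4 and 6–19).

**Steps most likely to fail**

Step 13 (Proposed new method). The carbopalladation of the hindered ring diene may be slow or may go to the wrong terminus, β-hydride elimination toward C-3 may compete, the face away from O-8 may be attacked (the two C-3 epimers need not behave alike), or the allyl may be closed by the C-8 hydroxyl.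

Step 9. Oligomerisation may outrun ring closure, and the amide base may deprotonate the enal at the C-15 methyl instead of the alkyne. The fallback sets out from 12: iodination of the terminal alkyne (N-iodosuccinimide, AgNO3 cat., acetone) should give the iodoalkyne, (Z)-5-[(4S,6R)-6-(iodoethynyl)-2,2,6-trimethyl-1,3-dioxan-4-yl]-2-methylpent-2-en-4-ynal F1. Nozaki–Hiyama–Kishi ring closure of F1 (CrCl2, NiCl2 cat., THF, high dilution), a non-basic carbonyl addition of an alkynylchromium species of trivalent chromium, comes back to the route at 14.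

Step 15. In ketone 20 the C-7 hydrogen is α to the ketone and allylic, so C-7 may epimerise or the exocyclic double bond may migrate into the ring; the ring may also prevent the chair transition state, so that hydride reaches the wrong face. The fallback sets out from 19 and bypasses 20 and 21: Mitsunobu esterification with angelic acid 22 (PPh3, DIAD, toluene, 0 °C) inverts C-8 and installs the ester in one operation, coming back to the route at 24. This fallback forms no new compound (F0).

**Further compounds**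

F1 | step 9 | (Z)-5-[(4S,6R)-6-(iodoethynyl)-2,2,6-trimethyl-1,3-dioxan-4-yl]-2-methylpent-2-en-4-ynal | O=C/C(C)=C\C#C[C@@H]1C[C@@](C)(OC(C)(C)O1)C#CI
F0 | step 15 | none | none
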